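## Structural features

The target is a 1,2,6-trisubstituted cyclohex-3-ene (ring A). C1 carries a five-carbon chain C7–C11, present as the chelated (Z)-enol of a 1,3-diketone and continued through an (E)-alkene (C10=C11) to a 4-hydroxy-3-methoxyphenyl ring. C2 bears a 3,4-dimethoxyphenyl group (Ar1) and C6 a 4-hydroxy-3-methoxyphenyl group (Ar2); the ring alkene is C3=C4 and C5 is the only ring methylene. The stereocentres C6, C1 and C2 are contiguous and all S, with the acyl carbon C7 cis to Ar2 and trans to Ar1. Fragile sites are the enolised β-diketone (retro-Claisen cleavage under basic nucleophiles), the two free phenols, the C1–H bond (α to a carbonyl, flanked by two benzylic carbons) and the C3=C4 alkene, which can drift into conjugation with Ar1 because C2–H is both allylic and benzylic. The real difficulty is to set the stereotriad in one absolute sense and also place the alkene at C3=C4, because a direct [4+2] construction leaves it at C4=C5. The key step uses the fact that bonds C1–C6 and C2–C3, with C7 cis to Ar2 and trans to Ar1, are the bonds and relative configuration of an endo adduct between a 1-Ar2-butadiene (C3–C6) and an (E)-Ar1-acryloyl unit (C1=C2). A silyl group on C3 of that adduct makes the C4=C5 alkene part of an allylsilane, and protodesilylation then moves the alkene to C3=C4 and removes the silicon.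

## Logic of the disconnections

20 ⇒ 19. The two phenolic O–H bonds are traced back to O–Si bonds. The phenols must be masked during enolate and Lewis-acid chemistry, and two identical silyl ethers allow one final unmasking. The forward step must cleave Si–O at near-neutral pH so that the enolised diketone and C1 are not disturbed.

19 ⇒ 13 + 17. The C8–C9 bond (α-carbon of the ring A ketone to the chain carbonyl) is cut as a Claisen retron. This separates the whole stereochemical content (13) from an achiral C6–C3 acyl unit (17) and makes the end game convergent. The forward step needs enolisation at the methyl group and not at C1, C- rather than O-acylation, and no epimerisation at C1.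

17 ⇒ 16 ⇒ 14. The C–Cl and O–Si bonds are removed to reach a commodity cinnamic acid. The only demand is that the aryl silyl ether survives carboxyl activation.

13 ⇒ 12 ⇒ 11. The C7–CH3 bond is cut (acyl substitution), and the C7–S bond of 12 is traced to the C7–N bond of 11. The imide needed for the key step is exchanged for an acyl donor that accepts exactly one methyl group. The forward steps need attack at the exocyclic carbonyl of a congested imide and a methyl nucleophile that stops at the ketone and is not basic enough to touch C1–H.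

11 ⇒ 10. A silyl group is put back on C3 and the alkene is moved to C4=C5. This uncovers the cyclohexene pattern of a Diels–Alder adduct and costs one extra stereocentre (C3) that is erased later. The forward step must protonate C5 only, must not move the new alkene into conjugation with Ar1, and must spare the aryl silyl ether.

10 ⇒ 5 + 9. Bonds C1–C6 and C2–C3 are cut together. Ring A and four stereocentres are traded for two flat, achiral components. The forward step must control regiochemistry (aryl terminus of 5 to C1), endo topology and the face of 9, and must work with a β-aryl dienophile of modest reactivity.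

9 ⇒ 6 + 7 (through 8). The N–C7 bond is cut as an N-acylation. The forward step must acylate the weakly nucleophilic carbamate nitrogen without conjugate addition or loss of the E geometry.

5 ⇒ 3 + 4, then 3 ⇒ 2 ⇒ 1. The central σ bond of the diene (future C4–C5) is cut between two sp2 carbons, so that both alkene geometries are carried in separately and joined with retention. Then the C=C bond of 3 is cut back to the aldehyde 2, and the O–Si bond of 2 to 1. The forward steps need E-selective one-carbon iodo-olefination and a coupling mild enough for the aryl silyl ether and the vinyl C–Si bond.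

## Other disconnections considered

Alternative 1: The cut is C1–C2, after C7 has been tied through an ester oxygen to C4. Ring A then comes from the six-membered lactone (4S,6R)-4-{4-[(tert-butyldimethylsilyl)oxy]-3-methoxyphenyl}-6-[(Z)-2-(3,4-dimethoxyphenyl)ethenyl]oxan-2-one A1.

- **Forward step:** O-silylation of the lithium enolate of A1 (LiN(i-Pr)2, Me3SiCl) and warming would start a [3,3] shift. Because C1 and C4 are already linked by C6–C5, the six reacting atoms can only stack as a boat. C1–C2 would form as O–C4 breaks, giving the trimethylsilyl ester A2 of the ring A acid with the alkene at C3=C4.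
- **In favour:** The configuration of a carbinol carbon (C4) would be transferred stereospecifically to C1 and C2. The alkene arrives in place with no traceless group, and A2 is at the oxidation level of 12. On these three points the alternative equals or beats the chosen plan.
- **Against:** Analysis of the bridged boat shows that C7 cis to Ar2 and trans to Ar1 requires a trans-4,6-disubstituted lactone and a (Z)-styryl group. This puts Ar1 on the concave side of the boat, next to C6. Contracting a six-membered lactone through a bicyclo[2.2.2]octane-like array is much more strained than the large-ring cases in which this reaction is dependable. The O–C4 bond is allylic to an electron-rich styrene, so ionisation with loss of stereochemical information should compete with the concerted shift.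
- **Comparison:** A1 needs two stereocentres and a Z-alkene made beforehand. The chosen plan creates every stereocentre from achiral partners in one catalytic step, so it should be shorter and mechanistically safer.

Alternative 2: The cut is the C3=C4 double bond itself. The precursor is the open-chain diene aldehyde (2S,3S)-3-{4-[(tert-butyldimethylsilyl)oxy]-3-methoxyphenyl}-2-[(1S)-1-(3,4-dimethoxyphenyl)prop-2-en-1-yl]hex-5-enal A3.

- **Forward step:** The second-generation Grubbs catalyst, RuCl2(H2IMes)(PCy3)(=CHPh), would join the vinyl group on C2 and the allyl group on C6 to give the ring A carbaldehyde A4.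
- **In favour:** Closing an unstrained cyclohexene from two monosubstituted alkenes is among the most dependable ring closures known. As a ring-forming event it is the better of the two. The alkene position is unambiguous, and A4 could reach the diketone by aldol addition and oxidation, one operation fewer than through 12 and 13.
- **Against:** The metathesis creates no stereocentre. The three contiguous tertiary centres of A3, two of them benzylic, would each need their own control element in an open chain. The formyl-bearing centre, flanked by two benzylic carbons, is prone to epimerisation, and ruthenium hydride species can move the terminal alkenes.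
- **Comparison:** The ring closure is safer, but the route to A3 is expected to be longer than the whole chosen sequence to 10.

Alternative 3: The cuts are C6–Ar2 and C1–C7 on a ring that is already six-membered.

- **Forward step:** Birch reduction of 3,4-dimethoxy-1,1'-biphenyl A5 would dearomatise the unsubstituted ring to 3-(3,4-dimethoxyphenyl)cyclohexa-1,4-diene A6, in which C1=C6 and C3=C4 are enantiotopic. A chiral bis-phosphine complex of zerovalent palladium (from Pd2(dba)3) would insert into tert-butyl(4-iodo-2-methoxyphenoxy)dimethylsilane A7, add Ar2 and palladium syn across C1=C6 on the face away from Ar1, insert CO and be released by methanol as the methyl ester A8.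
- **In favour:** This is the shortest plan on paper. Two new stereocentres are made and C2 is desymmetrised in one catalytic step from an achiral diene. No ring has to be built, and A8 is equivalent to 12 for the end game. In step economy it would clearly beat the chosen plan.
- **Against:** Three components must react in a fixed order. Direct methoxycarbonylation of the aryl–palladium bond should be faster than insertion of an unactivated internal alkene. The alkyl–palladium at C1 has a syn β-hydrogen on C2 (Ar1 being anti), so β-hydride elimination and chain walking toward the Ar1-conjugated alkene are likely. Nothing in A6 strongly differentiates C6 from C1 for aryl delivery. The skipped diene also isomerises and re-aromatises easily, and ring selectivity in the Birch step is a further question.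
- **Comparison:** The chosen cycloaddition belongs to a well-studied catalyst–substrate class and fixes regiochemistry and relative configuration by orbital and geometric rules. This alternative relies on kinetic preferences for which this substrate class offers no support.

Key step: step 5

Remark 1: Ring A locants C1–C6 and chain locants C7–C11 are used in names and text, and the 1,3-diketone is written as its chelated enol, the tautomer of the target.

Remark 2: CIP analysis gives (1S,2S,6S) for 20 and (1S,2S,3R,6S) for 10. Both describe the same arrangement at C1, C2 and C6, and no structural correction was found necessary. Compound 4 and the ligand (R,R)-t-Bu-box, 2,2'-(propane-2,2-diyl)bis[(4R)-4-tert-butyl-4,5-dihydro-1,3-oxazole], are taken as catalogue chemicals.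

## Route

Step 1
Reactants: 1 vanillin (4-hydroxy-3-methoxybenzaldehyde)
Product: 2 4-[(tert-butyldimethylsilyl)oxy]-3-methoxybenzaldehyde
Conditions: TBSCl, imidazole, CH2Cl2, 23 °C
Reagents that add atoms: tert-butyldimethylsilyl chloride, CC(C)(C)[Si](C)(C)Cl
Why: Imidazole-promoted silylation of the phenol; the aldehyde is untouched and the silyl ether masks the only acidic proton before organometallic and Lewis-acid steps.

Step 2
Reactants: 2 4-[(tert-butyldimethylsilyl)oxy]-3-methoxybenzaldehyde
Product: 3 tert-butyl{4-[(E)-2-iodoethenyl]-2-methoxyphenoxy}dimethylsilane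
Conditions: CrCl2 (6 equiv), CHI3 (2 equiv), THF–dioxane, 0 to 23 °C, dark
Reagents that add atoms: iodoform, IC(I)I
Why: Takai olefination: the geminal dichromium species from CHI3 and CrCl2 adds to the aldehyde and eliminates to give mainly the (E)-iodoalkene with aryl aldehydes; the non-basic medium leaves the aryl silyl ether intact.

Step 3
Reactants: 3 tert-butyl{4-[(E)-2-iodoethenyl]-2-methoxyphenoxy}dimethylsilane; 4 trimethyl[(E)-2-(4,4,5,5-tetramethyl-1,3,2-dioxaborolan-2-yl)ethenyl]silane
Product: 5 (1E,3E)-1-{4-[(tert-butyldimethylsilyl)oxy]-3-methoxyphenyl}-4-(trimethylsilyl)buta-1,3-diene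
Conditions: PdCl2(dppf) (5 mol %), K3PO4 (2 equiv), THF–H2O (10:1), 23 °C
Reagents that add atoms: none
Why: Suzuki–Miyaura coupling of an alkenyl iodide with an alkenyl boronate proceeds with retention at both alkenes, so the E,E diene should result; boron transmetallates far faster than the vinyl C–Si bond, and phosphate at room temperature is chosen to spare the aryl silyl ether.

Step 4
Reactants: 6 (E)-3-(3,4-dimethoxyphenyl)prop-2-enoic acid (3,4-dimethoxycinnamic acid); 7 1,3-oxazolidin-2-one
Product: 9 3-[(E)-3-(3,4-dimethoxyphenyl)prop-2-enoyl]-1,3-oxazolidin-2-one, via mixed pivalic anhydride 8 (not isolated)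
Conditions: t-BuCOCl, Et3N, THF, −20 °C; then 7, LiCl, −20 to 23 °C
Reagents that add atoms: none
Why: N-acylation through a mixed anhydride: the tert-butyl group blocks the pivaloyl carbonyl so the lithium-activated carbamate nitrogen attacks the cinnamoyl carbonyl; no strong base is present, so conjugate addition and E/Z isomerisation are avoided.

Step 5
Reactants: 5 (1E,3E)-1-{4-[(tert-butyldimethylsilyl)oxy]-3-methoxyphenyl}-4-(trimethylsilyl)buta-1,3-diene; 9 3-[(E)-3-(3,4-dimethoxyphenyl)prop-2-enoyl]-1,3-oxazolidin-2-one
Product: 10 3-{[(1S,2S,3R,6S)-6-{4-[(tert-butyldimethylsilyl)oxy]-3-methoxyphenyl}-2-(3,4-dimethoxyphenyl)-3-(trimethylsilyl)cyclohex-4-en-1-yl]carbonyl}-1,3-oxazolidin-2-one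
Conditions: [Cu((R,R)-t-Bu-box)](SbF6)2 (10–20 mol %, from CuCl2, AgSbF6 and the ligand, AgCl filtered off), CH2Cl2 (high concentration), −20 to 23 °C
Reagents that add atoms: none
Why: The imide 9 binds the cationic divalent copper centre through both carbonyl oxygens in a distorted square-planar chelate that locks the enoyl unit s-cis and lowers its LUMO, and the s-cis diene 5 then adds in a concerted, asynchronous [4+2] cycloaddition that is suprafacial on both partners, the closest known reaction type being the bis(oxazoline)–copper-catalysed Diels–Alder reaction of N-enoyl oxazolidinones (acyclic 1-substituted dienes with the acryloyl imide, cyclopentadiene with β-aryl imides). Ring A is closed by intermolecular cycloaddition, both new σ bonds (C1–C6 and C2–C3) forming in the same step through a six-membered aromatic transition state. Regiochemistry follows from the donor aryl group, which puts the larger HOMO coefficient on the remote, silyl-bearing diene terminus, so that this carbon leads bond formation to the electrophilic β-carbon C2 while the aryl-bearing terminus closes onto C1. C1 and C2 come out trans because the E geometry of 9 is conserved. C6 and C3 come out cis to each other because the E,E geometry of 5 is conserved. The endo orientation of the chelated carbonyl under the diene places C7 cis to Ar2 and to silicon, and the same topology keeps Ar1 away from the bulky SiMe3 group on the neighbouring carbon, so orbital and steric preferences reinforce each other. The absolute sense comes from the ligand: on the accepted square-planar model the (S,S)-ligand leaves the Re face of the α-carbon open, so the (R,R)-ligand is chosen to expose the Si face of C1 that leads to (1S,2S,3R,6S). The step thus needs regio-, endo- and face selectivity, secured by the aryl donor, by the chelated carbonyl together with the SiMe3/Ar1 repulsion, and by the tert-butyl groups of the ligand, while the non-coordinating SbF6 counter-ion supplies the Lewis acidity that a β-aryl imide requires.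

Step 6
Reactants: 10 3-{[(1S,2S,3R,6S)-6-{4-[(tert-butyldimethylsilyl)oxy]-3-methoxyphenyl}-2-(3,4-dimethoxyphenyl)-3-(trimethylsilyl)cyclohex-4-en-1-yl]carbonyl}-1,3-oxazolidin-2-one
Product: 11 3-{[(1S,2S,6S)-6-{4-[(tert-butyldimethylsilyl)oxy]-3-methoxyphenyl}-2-(3,4-dimethoxyphenyl)cyclohex-3-en-1-yl]carbonyl}-1,3-oxazolidin-2-one
Conditions: CF3CO2H (5 equiv), CH2Cl2, 0 °C, short reaction time; aq NaHCO3
Reagents that add atoms: none
Why: Protodesilylation of an allylsilane (SE2'): the proton adds to C5, the developing cation at C4 is stabilised by the C3–Si bond, and loss of silicon leaves the alkene at C3=C4 with C5 as the methylene. C3 becomes sp2, so its auxiliary stereocentre is erased while C1, C2 and C6 are not involved; aryl silyl ethers and the imide tolerate brief cold trifluoroacetic acid.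

Step 7
Reactants: 11 3-{[(1S,2S,6S)-6-{4-[(tert-butyldimethylsilyl)oxy]-3-methoxyphenyl}-2-(3,4-dimethoxyphenyl)cyclohex-3-en-1-yl]carbonyl}-1,3-oxazolidin-2-one
Product: 12 S-ethyl (1S,2S,6S)-6-{4-[(tert-butyldimethylsilyl)oxy]-3-methoxyphenyl}-2-(3,4-dimethoxyphenyl)cyclohex-3-ene-1-carbothioate
Conditions: EtSH, n-BuLi (LiSEt, 2 equiv), THF, 0 °C; aq NH4Cl
Reagents that add atoms: ethanethiol (as LiSEt), CCS
Why: Thiolate cleavage of an N-acyl oxazolidinone: the small, soft and weakly basic thiolate attacks the exocyclic carbonyl even of congested imides and should not enolise C1; the achiral oxazolidinone is released and the thioester is a mild acyl donor for the next step.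

Step 8
Reactants: 12 S-ethyl (1S,2S,6S)-6-{4-[(tert-butyldimethylsilyl)oxy]-3-methoxyphenyl}-2-(3,4-dimethoxyphenyl)cyclohex-3-ene-1-carbothioate
Product: 13 1-[(1S,2S,6S)-6-{4-[(tert-butyldimethylsilyl)oxy]-3-methoxyphenyl}-2-(3,4-dimethoxyphenyl)cyclohex-3-en-1-yl]ethan-1-one
Conditions: Me2CuLi (3 equiv, from MeLi and CuI), Et2O, −78 to −40 °C; aq NH4Cl
Reagents that add atoms: lithium dimethylcuprate, [Li+].C[Cu-]C
Why: Acyl substitution of a thioester by a lithium dialkylcuprate stops at the ketone because cuprates add only slowly to ketones at low temperature; the reagent is weakly basic, so the C1 stereocentre should be preserved.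

Step 9
Reactants: 14 ferulic acid ((E)-3-(4-hydroxy-3-methoxyphenyl)prop-2-enoic acid)
Product: 16 (E)-3-{4-[(tert-butyldimethylsilyl)oxy]-3-methoxyphenyl}prop-2-enoic acid, via silyl ester 15 (not isolated)
Conditions: TBSCl (2.4 equiv), imidazole, DMF, 23 °C; then AcOH–THF–H2O, 23 °C
Reagents that add atoms: tert-butyldimethylsilyl chloride, CC(C)(C)[Si](C)(C)Cl
Why: Exhaustive silylation followed by selective hydrolysis: silyl esters are cleaved by mild aqueous acid within minutes, whereas aryl silyl ethers are stable to it.

Step 10
Reactants: 16 (E)-3-{4-[(tert-butyldimethylsilyl)oxy]-3-methoxyphenyl}prop-2-enoic acid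
Product: 17 (E)-3-{4-[(tert-butyldimethylsilyl)oxy]-3-methoxyphenyl}prop-2-enoyl chloride
Conditions: (COCl)2, DMF (cat.), CH2Cl2, 0 to 23 °C; evaporate, use crude
Reagents that add atoms: oxalyl chloride, O=C(Cl)C(=O)Cl
Why: Acid chloride formation through the chloroiminium species from oxalyl chloride and DMF; the by-products are gases, the alkene geometry is not affected and the aryl silyl ether tolerates the anhydrous HCl formed.

Step 11
Reactants: 13 1-[(1S,2S,6S)-6-{4-[(tert-butyldimethylsilyl)oxy]-3-methoxyphenyl}-2-(3,4-dimethoxyphenyl)cyclohex-3-en-1-yl]ethan-1-one; 17 (E)-3-{4-[(tert-butyldimethylsilyl)oxy]-3-methoxyphenyl}prop-2-enoyl chloride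
Product: 19 (2Z,4E)-5-{4-[(tert-butyldimethylsilyl)oxy]-3-methoxyphenyl}-1-[(1S,2S,6S)-6-{4-[(tert-butyldimethylsilyl)oxy]-3-methoxyphenyl}-2-(3,4-dimethoxyphenyl)cyclohex-3-en-1-yl]-3-hydroxypenta-2,4-dien-1-one, via lithium enolate 18 (not isolated)
Conditions: LiN(SiMe3)2 (2.5 equiv), toluene–THF, −78 °C; then 17 (1.3 equiv), −78 to 0 °C; aq NH4Cl
Reagents that add atoms: none
Why: Claisen-type C-acylation of a kinetic lithium enolate: the bulky amide base at −78 °C removes a methyl proton and not the hindered C1–H, so C1 is not epimerised, and lithium enolates in a toluene-rich medium favour C- over O-acylation. The excess base converts the product into its stable lithium diketonate, which resists a second acylation and gives the chelated enol on work-up.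

Step 12
Reactants: 19 (2Z,4E)-5-{4-[(tert-butyldimethylsilyl)oxy]-3-methoxyphenyl}-1-[(1S,2S,6S)-6-{4-[(tert-butyldimethylsilyl)oxy]-3-methoxyphenyl}-2-(3,4-dimethoxyphenyl)cyclohex-3-en-1-yl]-3-hydroxypenta-2,4-dien-1-one
Product: 20 (2Z,4E)-1-[(1S,2S,6S)-2-(3,4-dimethoxyphenyl)-6-(4-hydroxy-3-methoxyphenyl)cyclohex-3-en-1-yl]-3-hydroxy-5-(4-hydroxy-3-methoxyphenyl)penta-2,4-dien-1-one (CNP0290899.2)
Conditions: n-Bu4NF (3 equiv), AcOH (3 equiv), THF, 0 °C
Reagents that add atoms: none
Why: Fluoride cleavage of both aryl silyl ethers, driven by the strength of the Si–F bond; buffering with acetic acid keeps the medium near neutral, so the enolised diketone should neither undergo retro-Claisen cleavage nor epimerise at C1.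

## Compound list

1 | vanillin (4-hydroxy-3-methoxybenzaldehyde) | COc1cc(C=O)ccc1O | starting material
2 | 4-[(tert-butyldimethylsilyl)oxy]-3-methoxybenzaldehyde | COc1cc(C=O)ccc1O[Si](C)(C)C(C)(C)C | intermediate
3 | tert-butyl{4-[(E)-2-iodoethenyl]-2-methoxyphenoxy}dimethylsilane | COc1cc(/C=C/I)ccc1O[Si](C)(C)C(C)(C)C | intermediate
4 | trimethyl[(E)-2-(4,4,5,5-tetramethyl-1,3,2-dioxaborolan-2-yl)ethenyl]silane | C[Si](C)(C)/C=C/B1OC(C)(C)C(C)(C)O1 | starting material
5 | (1E,3E)-1-{4-[(tert-butyldimethylsilyl)oxy]-3-methoxyphenyl}-4-(trimethylsilyl)buta-1,3-diene | COc1cc(/C=C/C=C/[Si](C)(C)C)ccc1O[Si](C)(C)C(C)(C)C | intermediate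
6 | (E)-3-(3,4-dimethoxyphenyl)prop-2-enoic acid (3,4-dimethoxycinnamic acid) | COc1ccc(/C=C/C(=O)O)cc1OC | starting material
7 | 1,3-oxazolidin-2-one | O=C1NCCO1 | starting material
8 | (E)-3-(3,4-dimethoxyphenyl)prop-2-enoic 2,2-dimethylpropanoic anhydride | COc1ccc(/C=C/C(=O)OC(=O)C(C)(C)C)cc1OC | intermediate
9 | 3-[(E)-3-(3,4-dimethoxyphenyl)prop-2-enoyl]-1,3-oxazolidin-2-one | COc1ccc(/C=C/C(=O)N2CCOC2=O)cc1OC | intermediate
10 | 3-{[(1S,2S,3R,6S)-6-{4-[(tert-butyldimethylsilyl)oxy]-3-methoxyphenyl}-2-(3,4-dimethoxyphenyl)-3-(trimethylsilyl)cyclohex-4-en-1-yl]carbonyl}-1,3-oxazolidin-2-one | O=C(N1CCOC1=O)[C@@H]2[C@@H](c3ccc(OC)c(OC)c3)[C@H]([Si](C)(C)C)C=C[C@@H]2c4ccc(O[Si](C)(C)C(C)(C)C)c(OC)c4 | intermediate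
11 | 3-{[(1S,2S,6S)-6-{4-[(tert-butyldimethylsilyl)oxy]-3-methoxyphenyl}-2-(3,4-dimethoxyphenyl)cyclohex-3-en-1-yl]carbonyl}-1,3-oxazolidin-2-one | O=C(N1CCOC1=O)[C@@H]2[C@@H](c3ccc(OC)c(OC)c3)C=CC[C@@H]2c4ccc(O[Si](C)(C)C(C)(C)C)c(OC)c4 | intermediate
12 | S-ethyl (1S,2S,6S)-6-{4-[(tert-butyldimethylsilyl)oxy]-3-methoxyphenyl}-2-(3,4-dimethoxyphenyl)cyclohex-3-ene-1-carbothioate | CCSC(=O)[C@@H]1[C@@H](c2ccc(OC)c(OC)c2)C=CC[C@@H]1c3ccc(O[Si](C)(C)C(C)(C)C)c(OC)c3 | intermediate
13 | 1-[(1S,2S,6S)-6-{4-[(tert-butyldimethylsilyl)oxy]-3-methoxyphenyl}-2-(3,4-dimethoxyphenyl)cyclohex-3-en-1-yl]ethan-1-one | CC(=O)[C@@H]1[C@@H](c2ccc(OC)c(OC)c2)C=CC[C@@H]1c3ccc(O[Si](C)(C)C(C)(C)C)c(OC)c3 | intermediate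
14 | ferulic acid ((E)-3-(4-hydroxy-3-methoxyphenyl)prop-2-enoic acid) | COc1cc(/C=C/C(=O)O)ccc1O | starting material
15 | tert-butyldimethylsilyl (E)-3-{4-[(tert-butyldimethylsilyl)oxy]-3-methoxyphenyl}prop-2-enoate | COc1cc(/C=C/C(=O)O[Si](C)(C)C(C)(C)C)ccc1O[Si](C)(C)C(C)(C)C | intermediate
16 | (E)-3-{4-[(tert-butyldimethylsilyl)oxy]-3-methoxyphenyl}prop-2-enoic acid | COc1cc(/C=C/C(=O)O)ccc1O[Si](C)(C)C(C)(C)C | intermediate
17 | (E)-3-{4-[(tert-butyldimethylsilyl)oxy]-3-methoxyphenyl}prop-2-enoyl chloride | COc1cc(/C=C/C(=O)Cl)ccc1O[Si](C)(C)C(C)(C)C | intermediate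
18 | lithium 1-[(1S,2S,6S)-6-{4-[(tert-butyldimethylsilyl)oxy]-3-methoxyphenyl}-2-(3,4-dimethoxyphenyl)cyclohex-3-en-1-yl]ethen-1-olate (lithium enolate of 13) | [Li+].[O-]C(=C)[C@@H]1[C@@H](c2ccc(OC)c(OC)c2)C=CC[C@@H]1c3ccc(O[Si](C)(C)C(C)(C)C)c(OC)c3 | intermediate
19 | (2Z,4E)-5-{4-[(tert-butyldimethylsilyl)oxy]-3-methoxyphenyl}-1-[(1S,2S,6S)-6-{4-[(tert-butyldimethylsilyl)oxy]-3-methoxyphenyl}-2-(3,4-dimethoxyphenyl)cyclohex-3-en-1-yl]-3-hydroxypenta-2,4-dien-1-one | COc1cc(/C=C/C(O)=C/C(=O)[C@@H]2[C@@H](c3ccc(OC)c(OC)c3)C=CC[C@@H]2c4ccc(O[Si](C)(C)C(C)(C)C)c(OC)c4)ccc1O[Si](C)(C)C(C)(C)C | intermediate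
20 | (2Z,4E)-1-[(1S,2S,6S)-2-(3,4-dimethoxyphenyl)-6-(4-hydroxy-3-methoxyphenyl)cyclohex-3-en-1-yl]-3-hydroxy-5-(4-hydroxy-3-methoxyphenyl)penta-2,4-dien-1-one (CNP0290899.2) | COc1cc(/C=C/C(O)=C/C(=O)[C@@H]2[C@@H](c3ccc(OC)c(OC)c3)C=CC[C@@H]2c2ccc(O)c(OC)c2)ccc1O | target

## Step count and least certain steps

Total step count: 12. Longest linear sequence: 9 steps (1 → 2 → 3 → 5 → 10 → 11 → 12 → 13 → 19 → 20, that is steps 1, 2, 3, 5, 6, 7, 8, 11 and 12).

Step 5 (key step). The most likely failure is slow cycloaddition, because the β-aryl imide is deactivated by its donor arene and the diene is substituted at both termini. Cationic oligomerisation or premature protodesilylation of the electron-rich diene at the Lewis acid may then overtake the productive pathway. Endo and facial selectivity may also erode if the mixture has to be warmed. The fallback replaces catalyst control by substrate control. Setting out from 6, activation as in step 4 and acylation of (4S)-4-benzyl-1,3-oxazolidin-2-one would give (4S)-4-benzyl-3-[(E)-3-(3,4-dimethoxyphenyl)prop-2-enoyl]-1,3-oxazolidin-2-one F1. F1 and 5 with Et2AlCl (1.4 equiv, CH2Cl2, −40 to −20 °C) should react through the cationic aluminium chelate, whose benzyl group covers the Re face of C1, to give the endo adduct (4S)-4-benzyl-3-{[(1S,2S,3R,6S)-6-{4-[(tert-butyldimethylsilyl)oxy]-3-methoxyphenyl}-2-(3,4-dimethoxyphenyl)-3-(trimethylsilyl)cyclohex-4-en-1-yl]carbonyl}-1,3-oxazolidin-2-one F2. Trifluoroacetic acid as in step 6 would give (4S)-4-benzyl-3-{[(1S,2S,6S)-6-{4-[(tert-butyldimethylsilyl)oxy]-3-methoxyphenyl}-2-(3,4-dimethoxyphenyl)cyclohex-3-en-1-yl]carbonyl}-1,3-oxazolidin-2-one F3. LiSEt as in step 7 would then release the auxiliary and give 12, where the route is rejoined.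

Step 3. Loss of the aryl silyl ether by the aqueous base, protodeboronation of the alkenyl boronate, or partial E/Z scrambling of the iodoalkene before coupling would lower the supply of pure E,E diene. Only the E,E isomer can react in step 5. The fallback builds the vinylsilane double bond instead of the central σ bond and avoids base altogether. Setting out from 2, Wittig homologation with Ph3P=CHCHO (toluene, 80 °C) would give (E)-3-{4-[(tert-butyldimethylsilyl)oxy]-3-methoxyphenyl}prop-2-enal F4. Takai-type olefination of F4 with Me3SiCHBr2 and CrCl2 (THF, 23 °C) should form the (E)-vinylsilane and return to 5.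

Step 7. Attack at the ring carbonyl with opening of the oxazolidinone may occur, because the acyl carbon is flanked by two aryl-bearing carbons. Slow conversion with gradual epimerisation at C1 is the other concern. The fallback changes both the nucleophile and the ketone synthesis. Setting out from 11, LiOOH (LiOH, H2O2, THF–H2O, 0 °C, short exposure to protect the aryl silyl ether) would give (1S,2S,6S)-6-{4-[(tert-butyldimethylsilyl)oxy]-3-methoxyphenyl}-2-(3,4-dimethoxyphenyl)cyclohex-3-ene-1-carboxylic acid F5. Hydroperoxide is the nucleophile most selective for the exocyclic carbonyl of hindered imides. MeLi (2.2 equiv, THF, −78 to 0 °C, Me3SiCl then aqueous quench) would convert the lithium carboxylate of F5 into the methyl ketone, returning at 13 and bypassing 12.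

Step 11. O-acylation, a second acylation, conjugate addition to the cinnamoyl unit, or proton transfer that equilibrates the enolate toward C1 and epimerises it may reduce the yield of the C-acylated product. The fallback reaches the diketone by aldol addition and oxidation. Setting out from 13, the enolate 18 (LiN(SiMe3)2, THF, −78 °C) would add to the aldehyde (E)-3-{4-[(tert-butyldimethylsilyl)oxy]-3-methoxyphenyl}prop-2-enal F4 (made from 2 as described for step 3). This would give (4E)-5-{4-[(tert-butyldimethylsilyl)oxy]-3-methoxyphenyl}-1-[(1S,2S,6S)-6-{4-[(tert-butyldimethylsilyl)oxy]-3-methoxyphenyl}-2-(3,4-dimethoxyphenyl)cyclohex-3-en-1-yl]-3-hydroxypent-4-en-1-one F6 as a mixture of carbinol epimers, which does not matter. Oxidation of F6 with Dess–Martin periodinane (NaHCO3, CH2Cl2, 0 to 23 °C) would return to 19.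

## Further compounds

F1 | step 5 | (4S)-4-benzyl-3-[(E)-3-(3,4-dimethoxyphenyl)prop-2-enoyl]-1,3-oxazolidin-2-one | COc1ccc(/C=C/C(=O)N2[C@@H](Cc3ccccc3)COC2=O)cc1OC
F2 | step 5 | (4S)-4-benzyl-3-{[(1S,2S,3R,6S)-6-{4-[(tert-butyldimethylsilyl)oxy]-3-methoxyphenyl}-2-(3,4-dimethoxyphenyl)-3-(trimethylsilyl)cyclohex-4-en-1-yl]carbonyl}-1,3-oxazolidin-2-one | O=C(N1[C@@H](Cc5ccccc5)COC1=O)[C@@H]2[C@@H](c3ccc(OC)c(OC)c3)[C@H]([Si](C)(C)C)C=C[C@@H]2c4ccc(O[Si](C)(C)C(C)(C)C)c(OC)c4
F3 | step 5 | (4S)-4-benzyl-3-{[(1S,2S,6S)-6-{4-[(tert-butyldimethylsilyl)oxy]-3-methoxyphenyl}-2-(3,4-dimethoxyphenyl)cyclohex-3-en-1-yl]carbonyl}-1,3-oxazolidin-2-one | O=C(N1[C@@H](Cc5ccccc5)COC1=O)[C@@H]2[C@@H](c3ccc(OC)c(OC)c3)C=CC[C@@H]2c4ccc(O[Si](C)(C)C(C)(C)C)c(OC)c4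
F4 | step 3 | (E)-3-{4-[(tert-butyldimethylsilyl)oxy]-3-methoxyphenyl}prop-2-enal | COc1cc(/C=C/C=O)ccc1O[Si](C)(C)C(C)(C)C
F5 | step 7 | (1S,2S,6S)-6-{4-[(tert-butyldimethylsilyl)oxy]-3-methoxyphenyl}-2-(3,4-dimethoxyphenyl)cyclohex-3-ene-1-carboxylic acid | OC(=O)[C@@H]1[C@@H](c2ccc(OC)c(OC)c2)C=CC[C@@H]1c3ccc(O[Si](C)(C)C(C)(C)C)c(OC)c3
F6 | step 11 | (4E)-5-{4-[(tert-butyldimethylsilyl)oxy]-3-methoxyphenyl}-1-[(1S,2S,6S)-6-{4-[(tert-butyldimethylsilyl)oxy]-3-methoxyphenyl}-2-(3,4-dimethoxyphenyl)cyclohex-3-en-1-yl]-3-hydroxypent-4-en-1-one | COc1cc(/C=C/C(O)CC(=O)[C@@H]2[C@@H](c3ccc(OC)c(OC)c3)C=CC[C@@H]2c4ccc(O[Si](C)(C)C(C)(C)C)c(OC)c4)ccc1O[Si](C)(C)C(C)(C)C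
A1 | alternative 1 | (4S,6R)-4-{4-[(tert-butyldimethylsilyl)oxy]-3-methoxyphenyl}-6-[(Z)-2-(3,4-dimethoxyphenyl)ethenyl]oxan-2-one | O=C1C[C@@H](c2ccc(O[Si](C)(C)C(C)(C)C)c(OC)c2)C[C@H](/C=C\c2ccc(OC)c(OC)c2)O1
A2 | alternative 1 | trimethylsilyl (1S,2S,6S)-6-{4-[(tert-butyldimethylsilyl)oxy]-3-methoxyphenyl}-2-(3,4-dimethoxyphenyl)cyclohex-3-ene-1-carboxylate | C[Si](C)(C)OC(=O)[C@@H]1[C@@H](c2ccc(OC)c(OC)c2)C=CC[C@@H]1c3ccc(O[Si](C)(C)C(C)(C)C)c(OC)c3
A3 | alternative 2 | (2S,3S)-3-{4-[(tert-butyldimethylsilyl)oxy]-3-methoxyphenyl}-2-[(1S)-1-(3,4-dimethoxyphenyl)prop-2-en-1-yl]hex-5-enal | O=C[C@H]([C@@H](c1ccc(OC)c(OC)c1)C=C)[C@@H](c1ccc(O[Si](C)(C)C(C)(C)C)c(OC)c1)CC=C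
A4 | alternative 2 | (1S,2S,6S)-6-{4-[(tert-butyldimethylsilyl)oxy]-3-methoxyphenyl}-2-(3,4-dimethoxyphenyl)cyclohex-3-ene-1-carbaldehyde | O=C[C@@H]1[C@@H](c2ccc(OC)c(OC)c2)C=CC[C@@H]1c3ccc(O[Si](C)(C)C(C)(C)C)c(OC)c3
A5 | alternative 3 | 3,4-dimethoxy-1,1'-biphenyl | COc1ccc(-c2ccccc2)cc1OC
A6 | alternative 3 | 3-(3,4-dimethoxyphenyl)cyclohexa-1,4-diene | COc1ccc(C2C=CCC=C2)cc1OC
A7 | alternative 3 | tert-butyl(4-iodo-2-methoxyphenoxy)dimethylsilane | COc1cc(I)ccc1O[Si](C)(C)C(C)(C)C
A8 | alternative 3 | methyl (1S,2S,6S)-6-{4-[(tert-butyldimethylsilyl)oxy]-3-methoxyphenyl}-2-(3,4-dimethoxyphenyl)cyclohex-3-ene-1-carboxylate | COC(=O)[C@@H]1[C@@H](c2ccc(OC)c(OC)c2)C=CC[C@@H]1c3ccc(O[Si](C)(C)C(C)(C)C)c(OC)c3
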